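## Structural features

The target is a 2′-hydroxyflavanone locked as its cyclic hemiketal. Ring C (O1, C2, C3, C4, C4a, C8a) is bridged from C2 to C4 by C1′–C2′–O of ring B, giving a 2,6-dioxabicyclo[3.3.1]nonane flanked by two benzene rings. Ring A is hexasubstituted: OMe on C5, a 2,2-dimethyl-2H-pyran fused through C6 and the C7 oxygen, a prenyl chain on C8, and the ring C junction at C4a/C8a. The stereocentres C2 (R) and C4 (R) are 1,3-related across the C3 methylene, and because the bridge can only be cis, C4 follows from C2, so there is one stereochemical task. Fragile elements are the hemiketal, the prenyl and chromene olefins (no hydrogenolysis, strong acid or unselective oxidants late on), and the C2–O1 bond. That bond is benzylic to an aryl with two ortho oxygens and β to the C4 carbonyl in the open form, so it can ionise under acid or open by retro-oxa-Michael under base. The real difficulty is to fix C2 as one enantiomer in a flavanone that racemises easily, while building a fully substituted phloroglucinol-type ring A with every substituent in place. The key step uses the fact that ring C without ring A, O1–C2–C3–C4(=O)–C4a=C8a, is a 2-aryl-2,3-dihydropyran-4-one, the formal cycloadduct of a ring B aldehyde and a 1-methoxy-3-silyloxybutadiene, so C2 can be set by a catalyst on an achiral aldehyde before ring A or any olefin exists.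

## Logic of the disconnections

**23 ⇒ 21.** Cut the C4–O bond of the bridge and the two O–Si bonds of ring B. The bridge is only the ring-chain tautomer of ketone 22, so it needs no step of its own. The bicycle and the C4 stereocentre drop out of the planning. The forward step must unmask ring B close to neutrality, because acid ionises C2–O1 and base opens ring C.

**21 ⇒ 20.** Cut the C5 O–CH3 bond. The C5 hydroxyl is kept free until the pyran is closed, because its hydrogen bond to C4=O steers that closure. The forward step must alkylate a chelated, flanked phenol without base.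

**20 ⇒ 17 + 18.** Cut the C6–C(sp2) bond and the O7–CMe2 bond of the pyran. Both form in one phenol–enal condensation/oxa-6π sequence, which removes a ring and five carbons. The forward step must close on O7 and not on O5; C8 is already blocked.

**17 ⇒ 8 + 14.** Cut C4a–C5 and C8–C8a. A [4+2] annulation brings in C5–C8, both ring A oxygens and the C8 prenyl group from an acyclic β-keto ester derivative. The forward step needs an activating group on C4a that can leave syn to the C8a hydrogen, and it must leave before a carbonyl appears at C7, or O1 would be expelled.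

**8 ⇒ 7 ⇒ 5.** Cut the S–O bond, then the C4a–S bond. C4a is the nucleophilic carbon of the vinylogous ester, so sulfur enters as an electrophile. The forward step must prefer that carbon over ring B.

**14 ⇒ 13 ⇒ 12 ⇒ 9 + 10.** Cut two O–Si bonds, then the bond between the γ-carbon of 9 and the CH2 of 10. The diene reduces to two commodity chemicals. The alkylation must occur at the γ-carbon.

**5 ⇒ 2 + 3 (key disconnection).** Cut C2–C3 and O1–C8a. Ring C and the only independent stereocentre fall back to an achiral aldehyde and a commercial diene. The forward step needs a chiral Lewis acid that differentiates the faces of a di-ortho-substituted formyl group.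

**2 ⇒ 1.** Cut two O–Si bonds; 1 is commercial.

## Other disconnections considered

**Alternative 1:** Ring B is removed last-to-first by cutting C1′–C2′, C5′–C6′ and C2′–C3′. In the forward step, irradiation of diazo enone A1 with siloxyalkyne A2 triggers Wolff rearrangement, [2+2] cycloaddition, four-electron ring opening and six-electron ring closure; the new 2′-phenol then closes onto C4 to give A3.
- In favour: it is convergent and its regiochemistry is fixed by the polarity of the ynol ether. The two ring B oxygens emerge already differentiated, and the electron-rich aryl that labilises C2–O1 is absent until the end. On these points it equals or betters the chosen plan, and its ring-forming cascade is better understood than step 8.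
- Against: C2 must be set as an alkynyl-bearing centre on a fully substituted chromanone, and the fragile siloxyalkyne must be made on that advanced material. The irradiation must also spare a 2H-chromene (photochemical ring opening), an aryl ketone and a prenyl olefin.
- Comparison: the chosen plan sets C2 earlier and on a simpler substrate, and the ring A/C half of A2 would alone need about as many steps as the whole chosen route.

**Alternative 2:** The cut is C4–C4a and C8a–O. Fluoride converts silyl triflate A4 into aryne A5, which inserts into the acid C–O bond of A6 to give hydroxyaryl ketone A7.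
- In favour: ring A arrives complete, the C5 methoxy directs the oxygen nucleophile to C8a (meta to it), and no late benzannulation is needed. On security of ring A construction this is better than the chosen plan.
- Against: A4 is a hexasubstituted arene carrying chromene, prenyl, silyl and triflate groups, so its synthesis is long. Ring C must then be closed by invertive displacement at a carbinol flanked by two ortho alkoxy groups, where ionisation and elimination threaten the configuration. The acetal protecting groups of A6 call for acid at the end.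
- Comparison: the chosen plan forms C2–O1 in the enantio-determining event and is shorter, but it carries the less precedented annulation.

**Alternative 3:** The cut is C3–C4 and O1–C2. A chiral Brønsted acid dehydrates salicyl alcohol A8 to ortho-quinone methide A9, which adds to vinylresorcinol A10 to give flavan A11.
- In favour: one catalytic step builds ring C and C2 from two unprotected phenols. It is shorter to the core and better in protecting-group economy than the chosen plan, and equal in being catalyst-controlled.
- Against: A11 has CH2 at C4 and H at C8. C4 would need benzylic oxidation in the presence of the more activated C2–H, the chromene and free phenols, and C8 would need a regioselective C-prenylation. A10 is a polymerisation-prone styrene.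
- Comparison: the chosen plan delivers the C4 carbonyl and the C8 prenyl group directly, at the cost of protecting ring B.

Key step: step 2

**Remarks on the chemistry**

- Locants follow flavanone numbering (O1, C2–C4, C4a, C5–C8, C8a; ring B primed). TBS = tert-butyldimethylsilyl. salen = dianion of N,N′-bis(3,5-di-tert-butylsalicylidene)cyclohexane-1,2-diamine; (salen)CrCl is its chloro complex of trivalent chromium.
- Assumption: hemiketal 23 is the tautomer that the free 2′-hydroxy-5-methoxy ketone 22 adopts at equilibrium.
- The structures are stereochemically consistent: C2 is R in 5 and in 23, since O1 > C1′ > C3 > H at every stage and the C2–H bond is never broken.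
- Three design choices:
  - Ring B carries silyl ethers, not acetal ethers. They cannot chelate the catalyst, they shield ring B from electrophiles, and they are removed by buffered fluoride, not acid.
  - C4a carries a sulfoxide, not a halogen. After cycloaddition the C8a hydrogen is cis to the C4a substituent and is not acidic, so only a syn-eliminating group can restore C4a=C8a. Electrophilic halogenation would also attack ring B.
  - The C8 prenyl group travels with the diene, which removes a separate O-prenylation/rearrangement sequence.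

## Route

**Step 1**
Reactants: 1 2,6-dihydroxybenzaldehyde
Product: 2 2,6-bis(tert-butyldimethylsilyloxy)benzaldehyde
Conditions: TBSCl, imidazole, DMF, 23 °C
Reagents that add atoms: tert-butyldimethylsilyl chloride, CC(C)(C)[Si](C)(C)Cl
Why: Standard silylation of phenols with a silyl chloride and imidazole.

**Step 2**
Reactants: 2 2,6-bis(tert-butyldimethylsilyloxy)benzaldehyde; 3 (E)-1-methoxy-3-(trimethylsilyloxy)buta-1,3-diene
Product: 5 (R)-2-[2,6-bis(TBSO)phenyl]-2,3-dihydro-4H-pyran-4-one, via dihydropyran cycloadduct 4 (not isolated)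
Conditions: (R,R)-(salen)CrCl (5 mol %), 4 Å molecular sieves, t-BuOMe, −20 → 23 °C; then CF3CO2H (cat.), CH2Cl2, 0 °C
Reagents that add atoms: none
Why: The aldehyde oxygen binds to the trivalent chromium centre, and the CH2 terminus of 3 attacks the Re face of the formyl carbon (C2–C3) while the carbonyl oxygen bonds to the methoxy-bearing terminus (O1–C8a) in a concerted, asynchronous [4+2] cycloaddition that gives 4. Trifluoroacetic acid then cleaves the silyl enol ether and expels methanol to give enone 5. The closest known reaction type is the (salen)CrCl-catalysed hetero-Diels–Alder reaction of this diene with aromatic aldehydes to 2-aryl-2,3-dihydropyran-4-ones. Ring C closes by the cycloaddition itself; if the reaction ran stepwise, the aldol adduct would close on acid treatment by 6-endo-trig oxa-Michael addition and loss of methanol, with the same outcome. C2 is the only new stereocentre and is set by the chiral ligand (catalyst control), since 2 is achiral; with simple aromatic aldehydes the (R,R)-complex is expected to give the R series, and the (S,S)-complex is equally available if the sense is reversed for this di-ortho-substituted aldehyde. The step needs regioselectivity, which the polarisation of the diene fixes, and enantiofacial selectivity, which is helped by single-point binding because the ortho silyl ethers cannot chelate the metal. The aryl silyl ethers and the new benzylic C2–O1 bond should survive the brief catalytic acid treatment at 0 °C.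

**Step 3**
Reactants: 5 (R)-2-[2,6-bis(TBSO)phenyl]-2,3-dihydro-4H-pyran-4-one
Product: 7 (R)-2-[2,6-bis(TBSO)phenyl]-5-(phenylsulfanyl)-2,3-dihydro-4H-pyran-4-one, via chloro sulfide adduct 6 (not isolated)
Conditions: PhSCl, CH2Cl2, −78 °C; then Et3N, −78 → 0 °C
Reagents that add atoms: benzenesulfenyl chloride, ClSc1ccccc1
Why: Electrophilic sulfenylation of the enol-ether carbon C4a (addition across C4a=C8a, then base-induced loss of HCl), the sulfur counterpart of the α-halogenation of 2,3-dihydropyran-4-ones. The push–pull alkene should react at −78 °C while the hindered silyloxyarene does not, and C2 is not involved.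

**Step 4**
Reactants: 7 (R)-2-[2,6-bis(TBSO)phenyl]-5-(phenylsulfanyl)-2,3-dihydro-4H-pyran-4-one
Product: 8 (2R)-2-[2,6-bis(TBSO)phenyl]-5-(phenylsulfinyl)-2,3-dihydro-4H-pyran-4-one
Conditions: mCPBA (1.0 equiv), NaHCO3, CH2Cl2, −78 → −40 °C
Reagents that add atoms: 3-chloroperoxybenzoic acid (mCPBA), OOC(=O)c1cccc(Cl)c1
Why: Sulfide-to-sulfoxide oxidation; one equivalent at low temperature should stop at the sulfoxide and leave the electron-poor C4a=C8a bond alone. The sulfur stereocentre is irrelevant because the group is expelled in step 8.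

**Step 5**
Reactants: 9 methyl acetoacetate; 10 prenyl bromide
Product: 12 methyl 7-methyl-3-oxooct-6-enoate, via acetoacetate dianion 11 (not isolated)
Conditions: NaH, THF, 0 °C; n-BuLi, 0 °C; then 10, 0 → 23 °C; aq. HCl
Reagents that add atoms: none
Why: γ-Alkylation of a β-keto ester dianion; the more basic terminal carbanion attacks the primary allylic bromide by SN2.

**Step 6**
Reactants: 12 methyl 7-methyl-3-oxooct-6-enoate
Product: 13 methyl 7-methyl-3-(trimethylsilyloxy)octa-2,6-dienoate
Conditions: Me3SiCl, Et3N, hexane, 23 °C
Reagents that add atoms: chlorotrimethylsilane, C[Si](C)(C)Cl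
Why: O-silylation of the enolised β-keto ester, the usual first stage of 1,3-bis(silyloxy)diene synthesis.

**Step 7**
Reactants: 13 methyl 7-methyl-3-(trimethylsilyloxy)octa-2,6-dienoate
Product: 14 1-methoxy-7-methyl-1,3-bis(trimethylsilyloxy)octa-1,3,6-triene
Conditions: LiN(iPr)2, THF, −78 °C; Me3SiCl, −78 → 23 °C
Reagents that add atoms: chlorotrimethylsilane, C[Si](C)(C)Cl
Why: γ-Deprotonation gives the extended ester enolate, which is O-silylated to the ketene acetal. Geometric isomers are acceptable because C5 and C8 become aromatic.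

**Step 8**
Reactants: 8 (2R)-2-[2,6-bis(TBSO)phenyl]-5-(phenylsulfinyl)-2,3-dihydro-4H-pyran-4-one; 14 1-methoxy-7-methyl-1,3-bis(trimethylsilyloxy)octa-1,3,6-triene
Product: 17 (2R)-2-[2,6-bis(TBSO)phenyl]-5,7-dihydroxy-8-(3-methylbut-2-enyl)chroman-4-one, via sulfinyl cycloadduct 15 (not isolated), via cyclohexadiene ketal 16 (not isolated)
Conditions: toluene, 0 → 23 °C, then 80 °C; then 0.5 M HCl, THF, 0 °C
Reagents that add atoms: none
Why: Proposed new method: the sulfinyl and carbonyl groups on C4a make C8a strongly electrophilic, so the nucleophilic C8 terminus of 14 should bond to C8a and its ketene-acetal carbon (C5) to C4a; the closest known reaction types are the cycloaddition–aromatisation of 1-alkoxy-1,3-bis(silyloxy)dienes with haloquinones and the Diels–Alder/sulfoxide-elimination of sulfinylquinones and 2-sulfinyl enones. In 15 the sulfoxide on C4a and the hydrogen on C8a are cis, so thermal syn-elimination of benzenesulfenic acid restores C4a=C8a (16) before a C7 carbonyl could expel O1; dilute acid then removes the C5 ketal and the trimethylsilyl groups to leave the aromatic 5,7-diol. A [3+3] mode through the C4 carbonyl is excluded because it would have to bridge ring C.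

**Step 9**
Reactants: 17 (2R)-2-[2,6-bis(TBSO)phenyl]-5,7-dihydroxy-8-(3-methylbut-2-enyl)chroman-4-one; 18 3-methylbut-2-enal
Product: 20 (8R)-8-[2,6-bis(TBSO)phenyl]-5-hydroxy-2,2-dimethyl-10-(3-methylbut-2-enyl)-7,8-dihydro-2H,6H-pyrano[3,2-g]chromen-6-one, via quinone methide dienone 19 (not isolated)
Conditions: (H3NCH2CH2NH3)(OAc)2 (20 mol %), toluene, 110 °C
Reagents that add atoms: none
Why: Phenol–enal condensation at C6 (Knoevenagel type) followed by oxa-6π electrocyclisation. C8 is blocked, so C6 is the only free nucleophilic carbon, and reversible closure should settle on the C7 oxygen because that keeps the C5 hydroxyl hydrogen-bonded to C4=O.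

**Step 10**
Reactants: 20 (8R)-8-[2,6-bis(TBSO)phenyl]-5-hydroxy-2,2-dimethyl-10-(3-methylbut-2-enyl)-7,8-dihydro-2H,6H-pyrano[3,2-g]chromen-6-one
Product: 21 (8R)-8-[2,6-bis(TBSO)phenyl]-5-methoxy-2,2-dimethyl-10-(3-methylbut-2-enyl)-7,8-dihydro-2H,6H-pyrano[3,2-g]chromen-6-one
Conditions: MeOH, PPh3, DIAD, THF, 0 → 23 °C
Reagents that add atoms: methanol, CO
Why: Mitsunobu O-alkylation of the only free phenol. It runs without base, so the ring C oxa-Michael equilibrium that could scramble C2 is not opened.

**Step 11**
Reactants: 21 (8R)-8-[2,6-bis(TBSO)phenyl]-5-methoxy-2,2-dimethyl-10-(3-methylbut-2-enyl)-7,8-dihydro-2H,6H-pyrano[3,2-g]chromen-6-one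
Product: 23 CNP0170313.2 [(2R,4R)-bridged hemiketal], via free dihydroxyflavanone 22 (not isolated)
Conditions: Bu4NF, AcOH, THF, 0 → 23 °C
Reagents that add atoms: none
Why: Buffered fluoride cleaves the aryl silyl ethers. The freed 2′-hydroxyl adds to the C4 ketone, which is no longer chelated after O-methylation; the bridge can only form on the face that carries the C2 aryl group, so C4 is set as R by C2 (substrate control, thermodynamic).

## Compound list

1 | 2,6-dihydroxybenzaldehyde | O=Cc1c(O)cccc1O | starting material
2 | 2,6-bis(tert-butyldimethylsilyloxy)benzaldehyde | O=Cc1c(O[Si](C)(C)C(C)(C)C)cccc1O[Si](C)(C)C(C)(C)C | intermediate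
3 | (E)-1-methoxy-3-(trimethylsilyloxy)buta-1,3-diene | CO/C=C/C(=C)O[Si](C)(C)C | starting material
4 | (2R)-2-[2,6-bis(TBSO)phenyl]-6-methoxy-4-(trimethylsilyloxy)-3,6-dihydro-2H-pyran (acetal carbon unassigned) | COC1C=C(O[Si](C)(C)C)C[C@@H](O1)c1c(O[Si](C)(C)C(C)(C)C)cccc1O[Si](C)(C)C(C)(C)C | intermediate
5 | (R)-2-[2,6-bis(TBSO)phenyl]-2,3-dihydro-4H-pyran-4-one | O=C1C[C@@H](OC=C1)c1c(O[Si](C)(C)C(C)(C)C)cccc1O[Si](C)(C)C(C)(C)C | intermediate
6 | (2R)-2-[2,6-bis(TBSO)phenyl]-6-chloro-5-(phenylsulfanyl)tetrahydro-4H-pyran-4-one (C5, C6 unassigned) | O=C1C[C@@H](OC(Cl)C1Sc1ccccc1)c1c(O[Si](C)(C)C(C)(C)C)cccc1O[Si](C)(C)C(C)(C)C | intermediate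
7 | (R)-2-[2,6-bis(TBSO)phenyl]-5-(phenylsulfanyl)-2,3-dihydro-4H-pyran-4-one | O=C1C[C@@H](OC=C1Sc1ccccc1)c1c(O[Si](C)(C)C(C)(C)C)cccc1O[Si](C)(C)C(C)(C)C | intermediate
8 | (2R)-2-[2,6-bis(TBSO)phenyl]-5-(phenylsulfinyl)-2,3-dihydro-4H-pyran-4-one (both configurations at sulfur) | O=C1C[C@@H](OC=C1S(=O)c1ccccc1)c1c(O[Si](C)(C)C(C)(C)C)cccc1O[Si](C)(C)C(C)(C)C | intermediate
9 | methyl acetoacetate | COC(=O)CC(C)=O | starting material
10 | prenyl bromide (1-bromo-3-methylbut-2-ene) | CC(C)=CCBr | starting material
11 | sodium lithium dianion of methyl acetoacetate | COC([O-])=CC([O-])=C.[Na+].[Li+] | intermediate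
12 | methyl 7-methyl-3-oxooct-6-enoate | COC(=O)CC(=O)CCC=C(C)C | intermediate
13 | methyl 7-methyl-3-(trimethylsilyloxy)octa-2,6-dienoate (C2=C3 isomer mixture) | COC(=O)C=C(O[Si](C)(C)C)CCC=C(C)C | intermediate
14 | 1-methoxy-7-methyl-1,3-bis(trimethylsilyloxy)octa-1,3,6-triene (isomer mixture at C1 and C3) | COC(O[Si](C)(C)C)=CC(O[Si](C)(C)C)=CCC=C(C)C | intermediate
15 | (2R)-2-[2,6-bis(TBSO)phenyl]-5-methoxy-8-(3-methylbut-2-enyl)-4a-(phenylsulfinyl)-5,7-bis(trimethylsilyloxy)-2,3,4a,5,8,8a-hexahydro-4H-chromen-4-one (cis ring fusion; other new centres unassigned) | O=C1C[C@@H](OC2C(CC=C(C)C)C(O[Si](C)(C)C)=CC(OC)(O[Si](C)(C)C)C12S(=O)c1ccccc1)c1c(O[Si](C)(C)C(C)(C)C)cccc1O[Si](C)(C)C(C)(C)C | intermediate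
16 | (2R)-2-[2,6-bis(TBSO)phenyl]-5-methoxy-8-(3-methylbut-2-enyl)-5,7-bis(trimethylsilyloxy)-2,3,5,8-tetrahydro-4H-chromen-4-one | O=C1C[C@@H](OC2=C1C(OC)(O[Si](C)(C)C)C=C(O[Si](C)(C)C)C2CC=C(C)C)c1c(O[Si](C)(C)C(C)(C)C)cccc1O[Si](C)(C)C(C)(C)C | intermediate
17 | (2R)-2-[2,6-bis(TBSO)phenyl]-5,7-dihydroxy-8-(3-methylbut-2-enyl)chroman-4-one | O=C1C[C@@H](Oc2c(CC=C(C)C)c(O)cc(O)c12)c1c(O[Si](C)(C)C(C)(C)C)cccc1O[Si](C)(C)C(C)(C)C | intermediate
18 | 3-methylbut-2-enal | CC(C)=CC=O | starting material
19 | (2R)-2-[2,6-bis(TBSO)phenyl]-5-hydroxy-6-(3-methylbut-2-enylidene)-8-(3-methylbut-2-enyl)-2,3-dihydro-4H-chromene-4,7(6H)-dione | O=C1C[C@@H](OC2=C(CC=C(C)C)C(=O)C(=CC=C(C)C)C(O)=C12)c1c(O[Si](C)(C)C(C)(C)C)cccc1O[Si](C)(C)C(C)(C)C | intermediate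
20 | (8R)-8-[2,6-bis(TBSO)phenyl]-5-hydroxy-2,2-dimethyl-10-(3-methylbut-2-enyl)-7,8-dihydro-2H,6H-pyrano[3,2-g]chromen-6-one | O=C1C[C@@H](Oc2c(CC=C(C)C)c3OC(C)(C)C=Cc3c(O)c12)c1c(O[Si](C)(C)C(C)(C)C)cccc1O[Si](C)(C)C(C)(C)C | intermediate
21 | (8R)-8-[2,6-bis(TBSO)phenyl]-5-methoxy-2,2-dimethyl-10-(3-methylbut-2-enyl)-7,8-dihydro-2H,6H-pyrano[3,2-g]chromen-6-one | O=C1C[C@@H](Oc2c(CC=C(C)C)c3OC(C)(C)C=Cc3c(OC)c12)c1c(O[Si](C)(C)C(C)(C)C)cccc1O[Si](C)(C)C(C)(C)C | intermediate
22 | (8R)-8-(2,6-dihydroxyphenyl)-5-methoxy-2,2-dimethyl-10-(3-methylbut-2-enyl)-7,8-dihydro-2H,6H-pyrano[3,2-g]chromen-6-one (open keto form) | O=C1C[C@@H](Oc2c(CC=C(C)C)c3OC(C)(C)C=Cc3c(OC)c12)c1c(O)cccc1O | intermediate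
23 | CNP0170313.2, the (2R,4R) hemiketal of 22 bridged from the 2′-oxygen to C4 | COc1c2c(c(CC=C(C)C)c3c1[C@@]1(O)C[C@@H](O3)c3c(O)cccc3O1)OC(C)(C)C=C2 | target

## Step count and least certain steps

Total: 11 steps. Longest linear sequence: 8 steps (1, 2, 3, 4, 8, 9, 10, 11) from 1; the diene branch (steps 5–7) joins at step 8.

**Step 8 (new method).**
- What may go wrong: the diene may add to C8a by conjugate addition only, without forming the C4a–C5 bond. After sulfoxide elimination the material would then stall at the keto ester F2 described below, which base should still close to 17. Silicon transfer from the ketene acetal to the sulfoxide oxygen may trigger Pummerer-type reduction instead of cycloaddition. Premature hydrolysis of the C7 silyl enol ether, before the sulfoxide has left, would open ring C by loss of O1.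
- Fallback (known reaction types; oxidation level set by palladium instead of sulfur): it sets out from 5 and 14 and returns at 17. Catalytic Me3SiOTf in CH2Cl2 at −78 °C promotes Mukaiyama–Michael addition of the terminal carbon of 14 to C8a of 5 and leaves ring C as a regiodefined silyl enol ether, the bis-silyl conjugate adduct F1. Saegusa–Ito oxidation of that enol ether with Pd(OAc)2 in MeCN reinstates C4a=C8a and, after aqueous work-up, gives the 6-substituted dihydropyranone keto ester F2. DBU in toluene then closes C4a onto the ester carbon in a Claisen (Dieckmann-type) condensation, and loss of methanol and enolisation give 17. Ring C holds this condensation in the Claisen mode, because aldol closure onto C4 would have to bridge the pyranone.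

**Step 2 (key step).**
- What may go wrong: slow turnover, because the di-ortho-substituted, electron-rich aldehyde binds weakly to the metal, and poor facial selectivity, because the ortho groups change how the formyl group sits in the chiral pocket.
- Fallback (aldol/condensation instead of cycloaddition): it sets out from 2 and returns at 5. A Ti(OiPr)4/BINOL-catalysed Mukaiyama aldol addition of 2-(trimethylsilyloxy)propene, with the BINOL antipode chosen for the R carbinol, gives after mild acidic work-up the (R)-β-hydroxy ketone F3. Heating with N,N-dimethylformamide dimethyl acetal converts its methyl ketone into the enaminone F4, and mild acid closes ring C by oxa-Michael addition of the carbinol and loss of dimethylamine to give 5.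

**Step 3.**
- What may go wrong: competing sulfenylation of ring B, or addition without clean elimination.
- Fallback (cross-coupling instead of electrophilic substitution): it sets out from 5 and returns at 7. Iodine and pyridine in CH2Cl2 give the α-iodo enone F5, chemoselectively because iodine does not attack the arene. Coupling with PhSH under Pd2(dba)3/Xantphos and iPr2NEt in dioxane gives 7.

**Step 9.**
- What may go wrong: closure onto the C5 oxygen, giving the angular pyran, or partial loss of configuration at C2 through reversible opening of ring C in hot toluene with an amine salt.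
- Fallback (oxygen attached first, then sigmatropic ring construction): it sets out from 17 and returns at 20. Selective alkylation of the unchelated C7 hydroxyl with 3-chloro-3-methylbut-1-yne (K2CO3, KI, CuI, acetone) gives the 7-O-(1,1-dimethylpropargyl) ether F6. Heating in xylene at 140 °C effects propargyl Claisen rearrangement to C6 (the only free ortho carbon), hydrogen shift and oxa-6π closure to give 20.

**Step 10.**
- What may go wrong: sluggish alkylation, because the C5 hydroxyl is hydrogen-bonded and flanked by C4=O and the pyran vinyl carbon.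
- Fallback (methylate before the pyran is closed): it sets out from 17 and returns at 21. The 7-O-(1,1-dimethylpropargyl) ether F6 is made as above and its less hindered C5 hydroxyl is methylated with MeI and K2CO3 in acetone to give the 5-O-methyl propargyl ether F7. The same thermal rearrangement in xylene at 140 °C then gives 21 directly.

## Further compounds

F1 | step 8 | methyl 4-{(6R)-6-[2,6-bis(TBSO)phenyl]-4-(trimethylsilyloxy)-5,6-dihydro-2H-pyran-2-yl}-7-methyl-3-(trimethylsilyloxy)octa-2,6-dienoate (new centres unassigned) | COC(=O)C=C(O[Si](C)(C)C)C(CC=C(C)C)C1C=C(O[Si](C)(C)C)C[C@@H](O1)c1c(O[Si](C)(C)C(C)(C)C)cccc1O[Si](C)(C)C(C)(C)C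
F2 | step 8 | methyl 4-{(2R)-2-[2,6-bis(TBSO)phenyl]-4-oxo-3,4-dihydro-2H-pyran-6-yl}-7-methyl-3-oxooct-6-enoate | COC(=O)CC(=O)C(CC=C(C)C)C1=CC(=O)C[C@@H](O1)c1c(O[Si](C)(C)C(C)(C)C)cccc1O[Si](C)(C)C(C)(C)C
F3 | step 2 | (R)-4-[2,6-bis(TBSO)phenyl]-4-hydroxybutan-2-one | CC(=O)C[C@@H](O)c1c(O[Si](C)(C)C(C)(C)C)cccc1O[Si](C)(C)C(C)(C)C
F4 | step 2 | (R,E)-5-[2,6-bis(TBSO)phenyl]-1-(dimethylamino)-5-hydroxypent-1-en-3-one | CN(C)/C=C/C(=O)C[C@@H](O)c1c(O[Si](C)(C)C(C)(C)C)cccc1O[Si](C)(C)C(C)(C)C
F5 | step 3 | (R)-2-[2,6-bis(TBSO)phenyl]-5-iodo-2,3-dihydro-4H-pyran-4-one | O=C1C[C@@H](OC=C1I)c1c(O[Si](C)(C)C(C)(C)C)cccc1O[Si](C)(C)C(C)(C)C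
F6 | step 9 | (2R)-2-[2,6-bis(TBSO)phenyl]-5-hydroxy-7-(2-methylbut-3-yn-2-yloxy)-8-(3-methylbut-2-enyl)chroman-4-one | O=C1C[C@@H](Oc2c(CC=C(C)C)c(OC(C)(C)C#C)cc(O)c12)c1c(O[Si](C)(C)C(C)(C)C)cccc1O[Si](C)(C)C(C)(C)C
F7 | step 10 | (2R)-2-[2,6-bis(TBSO)phenyl]-5-methoxy-7-(2-methylbut-3-yn-2-yloxy)-8-(3-methylbut-2-enyl)chroman-4-one | O=C1C[C@@H](Oc2c(CC=C(C)C)c(OC(C)(C)C#C)cc(OC)c12)c1c(O[Si](C)(C)C(C)(C)C)cccc1O[Si](C)(C)C(C)(C)C
A1 | alternative 1 | 1-diazobut-3-en-2-one | C=CC(=O)C=[N+]=[N-]
A2 | alternative 1 | (8R)-5-methoxy-2,2-dimethyl-10-(3-methylbut-2-enyl)-8-[(triisopropylsilyloxy)ethynyl]-7,8-dihydro-2H,6H-pyrano[3,2-g]chromen-6-one | COc1c2C=CC(C)(C)Oc2c(CC=C(C)C)c2O[C@H](CC(=O)c12)C#CO[Si](C(C)C)(C(C)C)C(C)C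
A3 | alternative 1 | 6′-O-triisopropylsilyl ether of the target | COc1c2c(c(CC=C(C)C)c3c1[C@@]1(O)C[C@@H](O3)c3c(O[Si](C(C)C)(C(C)C)C(C)C)cccc3O1)OC(C)(C)C=C2
A4 | alternative 2 | 5-methoxy-2,2-dimethyl-8-(3-methylbut-2-enyl)-6-(trimethylsilyl)-2H-chromen-7-yl trifluoromethanesulfonate | COc1c([Si](C)(C)C)c(OS(=O)(=O)C(F)(F)F)c(CC=C(C)C)c2OC(C)(C)C=Cc12
A5 | alternative 2 | 6,7-didehydro-5-methoxy-2,2-dimethyl-8-(3-methylbut-2-enyl)-2H-chromene (aryne) | COC1=C2C=CC(C)(C)OC2=C(CC=C(C)C)C#C1
A6 | alternative 2 | (S)-3-[2,6-bis(methoxymethoxy)phenyl]-3-(tert-butyldimethylsilyloxy)propanoic acid | OC(=O)C[C@H](O[Si](C)(C)C(C)(C)C)c1c(OCOC)cccc1OCOC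
A7 | alternative 2 | (S)-3-[2,6-bis(methoxymethoxy)phenyl]-3-(tert-butyldimethylsilyloxy)-1-[7-hydroxy-5-methoxy-2,2-dimethyl-8-(3-methylbut-2-enyl)-2H-chromen-6-yl]propan-1-one | COc1c2c(c(CC=C(C)C)c(O)c1C(=O)C[C@H](O[Si](C)(C)C(C)(C)C)c1c(OCOC)cccc1OCOC)OC(C)(C)C=C2
A8 | alternative 3 | 6-(hydroxymethyl)-5-methoxy-2,2-dimethyl-2H-chromen-7-ol | COc1c(CO)c(O)cc2OC(C)(C)C=Cc12
A9 | alternative 3 | 5-methoxy-2,2-dimethyl-6-methylidene-2H-chromen-7(6H)-one (ortho-quinone methide) | COC1=C2C=CC(C)(C)OC2=CC(=O)C1=C
A10 | alternative 3 | 2-vinylresorcinol | C=Cc1c(O)cccc1O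
A11 | alternative 3 | (8R)-8-(2,6-dihydroxyphenyl)-5-methoxy-2,2-dimethyl-7,8-dihydro-2H,6H-pyrano[3,2-g]chromene | COc1c2c(cc3c1CC[C@@H](O3)c1c(O)cccc1O)OC(C)(C)C=C2
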